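**Plan**
- Retrosynthesis: cut the C11–O aryl ether (umbelliferone) and the angelate ester. Then cut C5–C10 and C3–C4 together, which opens rings B and A at once to an acyclic alkene–enal–aldehyde. Finally cut C9–C10 to (2S,3S)-2,3-epoxygeraniol and a 2-metallated butene carrying a masked aldehyde.
- Enabling feature: C10 can be reached as a tertiary radical from a 1,1-disubstituted alkene that lies 1,6 to the enal β-carbon C5 (ring B). The enolate carbon C4 that results lies 1,6 to the aldehyde carbon C3 (ring A), and ring A carries the aldol pattern C3–OH/C4–CH2O.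
- Helper: O8 and O11 are tied in a 2,2-di-tert-butyl-1,3,2-dioxasilinane. This temporary ring can only be fused to ring B through two equatorial bonds; it is removed with fluoride before the ether is made.
- Forward: geraniol → epoxide → copper-catalysed opening at C2 → silylene → enal (SeO2, MnO2) → free aldehyde → one-pot closure of ring B then ring A → angelate → desilylation → Mitsunobu ether.
- Stereochemistry: C8 and C9 come from the Sharpless epoxidation and the invertive epoxide opening. C10, C5, C4 and C3 are set in the key step under control of the C8/C9 pair held in the silylene ring.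

Key step: step 7

Remark: drimane-type numbering is used. Ring A is C1–C5 and C10; ring B is C5–C10; C11 is the CH2O arm on C9; the oxygenated one-carbon arm on C4 is written C4-CHO or C4-CH2O. Compound 3 is used as its commercial THF solution.

**Step 1**
Reactants: 1 geraniol
Product: 2 (2S,3S)-2,3-epoxygeraniol
Conditions: Ti(OiPr)4 (5 mol %), L-(+)-diethyl tartrate (6 mol %), t-BuOOH, 4 Å MS, CH2Cl2, −20 °C
Reagents that add atoms: tert-butyl hydroperoxide, CC(C)(C)OO
Why: Sharpless asymmetric epoxidation; the titanium tartrate complex binds the allylic hydroxyl and delivers oxygen to one face of the 2,3-alkene, setting (2S,3S) with L-(+)-tartrate and leaving the remote 6,7-alkene untouched.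

**Step 2**
Reactants: 3 (1,3-dioxolan-2-ylmethyl)magnesium bromide; 4 2,3-dibromoprop-1-ene
Product: 5 2-(3-bromobut-3-en-1-yl)-1,3-dioxolane
Conditions: Li2CuCl4 (3 mol %), THF, −10 °C → rt
Reagents that add atoms: none
Why: Copper-catalysed allylic substitution of the allylic bromide by the Grignard reagent (SN2 and SN2' give the same product); the vinylic bromide does not react.

**Step 3**
Reactants: 2 (2S,3S)-2,3-epoxygeraniol; 5 2-(3-bromobut-3-en-1-yl)-1,3-dioxolane
Product: 7 (2R,3S)-2-[4-(1,3-dioxolan-2-yl)but-1-en-2-yl]-3,7-dimethyloct-6-ene-1,3-diol, via alkenylmagnesium bromide 6 (not isolated)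
Conditions: 5, Mg, THF, 40 °C; then CuBr·SMe2 (10 mol %), 2 (0.4 equiv), THF, −30 → 0 °C; aq NH4Cl
Reagents that add atoms: none
Why: Copper-catalysed ring opening of a 2,3-epoxy alcohol by an alkenyl Grignard reagent; attack occurs anti at the secondary C2 because C3 is fully substituted, so C2 (later C9) is set with inversion and the C3–O bond (later C8–O) is retained.

**Step 4**
Reactants: 7 the 1,3-diol
Product: 8 (4S,5R)-2,2-di-tert-butyl-5-[4-(1,3-dioxolan-2-yl)but-1-en-2-yl]-4-methyl-4-(4-methylpent-3-en-1-yl)-1,3,2-dioxasilinane
Conditions: t-Bu2Si(OTf)2 (1.05 equiv), 2,6-lutidine, CH2Cl2, −40 → 0 °C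
Reagents that add atoms: di-tert-butylsilyl bis(trifluoromethanesulfonate), CC(C)(C)[Si](OS(=O)(=O)C(F)(F)F)(OS(=O)(=O)C(F)(F)F)C(C)(C)C
Why: Silylene protection of a 1,3-diol; the six-membered ring masks both hydroxyls and ties O8 to O11 so that ring B can later form only with both in equatorial positions; no stereocenter is touched.

**Step 5**
Reactants: 8 the silylene
Product: 10 (2E)-5-[(4S,5R)-2,2-di-tert-butyl-5-[4-(1,3-dioxolan-2-yl)but-1-en-2-yl]-4-methyl-1,3,2-dioxasilinan-4-yl]-2-methylpent-2-enal, via allylic alcohol 9 (not isolated)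
Conditions: SeO2 (0.3 equiv), t-BuOOH, salicylic acid (cat.), CH2Cl2, rt; then MnO2, CH2Cl2, rt
Reagents that add atoms: selenium dioxide, O=[Se]=O; tert-butyl hydroperoxide, CC(C)(C)OO (reoxidises selenium and is the final source of the new oxygen)
Why: Selenium dioxide allylic oxidation (ene reaction, then [2,3]-sigmatropic shift) is fastest at the (E)-methyl of the electron-rich trisubstituted prenyl terminus and gives the (E)-allylic alcohol, which MnO2 oxidises selectively to the (E)-enal.

**Step 6**
Reactants: 10 the enal acetal
Product: 11 (2E)-5-[(4S,5R)-2,2-di-tert-butyl-4-methyl-5-(5-oxopent-1-en-2-yl)-1,3,2-dioxasilinan-4-yl]-2-methylpent-2-enal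
Conditions: PPTS (cat.), acetone/H2O (10:1), 55 °C
Reagents that add atoms: water, O
Why: Acid-catalysed acetal hydrolysis unmasks the C3 aldehyde; the hindered silylene and the enal should tolerate pyridinium tosylate.

**Step 7**
Reactants: 11 the alkene–enal–aldehyde
Product: 13 silylene-bridged trans-decalin diol (3R,4S,5S,8S,9R,10R) with equatorial 3-OH, equatorial C4-CH2OH and axial 4-, 8- and 10-CH3, via hydroxy aldehyde 12 (not isolated)
Conditions: Fe(acac)3 (30 mol %), PhSiH3 (2.5 equiv), EtOH/THF (3:1), 0.01 M, 0 °C → rt; then NaBH4, 0 °C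
Reagents that add atoms: none
Why: Hydrogen-atom transfer from the iron hydride formed from Fe(acac)3 and PhSiH3 to the CH2 terminus of the 1,1-disubstituted alkene gives the tertiary C10 radical (the new CH3 is the angular methyl), which adds 6-exo-trig to the enal β-carbon C5 (ring B, bond C5–C10); divalent iron reduces the α-formyl radical to a trivalent iron (E)-enolate, whose C4 attacks the C3 aldehyde in a 6-(enolexo)-exo-trig aldol (ring A, bond C3–C4), and NaBH4 then reduces the neopentyl aldehyde before retro-aldol can intervene. The closest known reaction type is the hydrogen-atom-transfer-initiated radical conjugate addition–aldol (radical–polar crossover) annulation and polycyclization of alkenyl aldehydes with α-branched enals. C5: the dioxasilinane can be fused to the forming ring B only through two equatorial bonds, so the chair has O8 and C11 equatorial, the C8 methyl axial and the enal arm equatorial, which puts H5 on the face of H9; C10: at the planar radical the small methyl takes the crowded pseudoaxial site next to the axial C8 methyl and the CH2CH2CHO arm the pseudoequatorial one, giving the trans ring fusion. C4: allylic 1,3-strain makes H5 eclipse the enolate double bond, so the formyl carbon ends equatorial and the C4 methyl axial, syn to the C10 methyl; C3: the enolate oxygen, anti to C5 as inherited from the s-trans enal, chelates the aldehyde oxygen in a chair Zimmerman–Traxler array that places the new hydroxyl equatorial. The step needs hydrogen-atom transfer to the electron-rich 1,1-disubstituted alkene and not to the enal or the aldehydes, which the alkene-selective iron hydride secures, and ring closure faster than reduction of the radical or intermolecular addition, which the activated intramolecular acceptor and high dilution secure.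

**Step 8**
Reactants: 13 the diol; 14 angelic acid, (2Z)-2-methylbut-2-enoic acid
Product: 16 mono-angelate at C4-CH2O of 13 (3-OH free, silylene intact), via mixed anhydride 15 (not isolated)
Conditions: 14, 2,4,6-trichlorobenzoyl chloride, Et3N, toluene, rt; then 13, toluene, 70 °C
Reagents that add atoms: none
Why: Yamaguchi esterification through the mixed anhydride without DMAP should transfer the angeloyl group without Z to E isomerisation, and the bulky anhydride acylates the primary neopentyl hydroxyl in preference to the secondary C3 hydroxyl next to quaternary C4.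

**Step 9**
Reactants: 16 the angelate silylene
Product: 17 angelate triol (3R,4S,5S,8S,9R,10R) with free 3-OH, 8-OH and C11-OH
Conditions: HF·pyridine, pyridine/THF, 0 °C → rt
Reagents that add atoms: none
Why: Fluoride cleavage of the silylene (strong Si–F bond) frees the C8 and C11 hydroxyls under buffered conditions that leave the angelate and the tertiary carbinol intact.

**Step 10**
Reactants: 17 the angelate triol; 18 umbelliferone (7-hydroxycoumarin)
Product: 19 CNP0139045.1
Conditions: 18, PPh3, DIAD, THF, 0 → 50 °C
Reagents that add atoms: none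
Why: Mitsunobu etherification; the acidic phenol displaces the oxyphosphonium of the only primary hydroxyl (C11, no stereocenter), while the tertiary C8 and the hindered secondary C3 hydroxyls are not activated.

**Compound list**
1 | geraniol, (2E)-3,7-dimethylocta-2,6-dien-1-ol | CC(C)=CCC/C(C)=C/CO | starting material
2 | (2S,3S)-2,3-epoxygeraniol, [(2S,3S)-3-methyl-3-(4-methylpent-3-en-1-yl)oxiran-2-yl]methanol | CC(C)=CCC[C@]1(C)O[C@H]1CO | intermediate
3 | (1,3-dioxolan-2-ylmethyl)magnesium bromide | Br[Mg]CC1OCCO1 | starting material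
4 | 2,3-dibromoprop-1-ene | BrCC(Br)=C | starting material
5 | 2-(3-bromobut-3-en-1-yl)-1,3-dioxolane | C=C(Br)CCC1OCCO1 | intermediate
6 | [4-(1,3-dioxolan-2-yl)but-1-en-2-yl]magnesium bromide | C=C([Mg]Br)CCC1OCCO1 | intermediate (not isolated)
7 | (2R,3S)-2-[4-(1,3-dioxolan-2-yl)but-1-en-2-yl]-3,7-dimethyloct-6-ene-1,3-diol | CC(C)=CCC[C@](C)(O)[C@@H](CO)C(=C)CCC1OCCO1 | intermediate
8 | (4S,5R)-2,2-di-tert-butyl-5-[4-(1,3-dioxolan-2-yl)but-1-en-2-yl]-4-methyl-4-(4-methylpent-3-en-1-yl)-1,3,2-dioxasilinane | CC(C)=CCC[C@]1(C)O[Si](C(C)(C)C)(C(C)(C)C)OC[C@H]1C(=C)CCC2OCCO2 | intermediate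
9 | (2E)-5-[(4S,5R)-2,2-di-tert-butyl-5-[4-(1,3-dioxolan-2-yl)but-1-en-2-yl]-4-methyl-1,3,2-dioxasilinan-4-yl]-2-methylpent-2-en-1-ol | OC/C(C)=C/CC[C@]1(C)O[Si](C(C)(C)C)(C(C)(C)C)OC[C@H]1C(=C)CCC2OCCO2 | intermediate (not isolated)
10 | (2E)-5-[(4S,5R)-2,2-di-tert-butyl-5-[4-(1,3-dioxolan-2-yl)but-1-en-2-yl]-4-methyl-1,3,2-dioxasilinan-4-yl]-2-methylpent-2-enal | O=C/C(C)=C/CC[C@]1(C)O[Si](C(C)(C)C)(C(C)(C)C)OC[C@H]1C(=C)CCC2OCCO2 | intermediate
11 | (2E)-5-[(4S,5R)-2,2-di-tert-butyl-4-methyl-5-(5-oxopent-1-en-2-yl)-1,3,2-dioxasilinan-4-yl]-2-methylpent-2-enal | O=C/C(C)=C/CC[C@]1(C)O[Si](C(C)(C)C)(C(C)(C)C)OC[C@H]1C(=C)CCC=O | intermediate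
12 | silylene-bridged hydroxy aldehyde: trans-decalin (3R,4R,5S,8S,9R,10R) with equatorial 3-OH, equatorial 4-CHO, axial 4-, 8- and 10-CH3, and O8 and O11 joined by Si(t-Bu)2 | O=C[C@]1(C)[C@H]2CC[C@]3(C)O[Si](C(C)(C)C)(C(C)(C)C)OC[C@H]3[C@]2(C)CC[C@H]1O | intermediate (not isolated)
13 | silylene-bridged diol: as 12 with C4-CH2OH in place of CHO, (3R,4S,5S,8S,9R,10R) | OC[C@]1(C)[C@H]2CC[C@]3(C)O[Si](C(C)(C)C)(C(C)(C)C)OC[C@H]3[C@]2(C)CC[C@H]1O | intermediate
14 | angelic acid, (2Z)-2-methylbut-2-enoic acid | C/C=C(/C)C(O)=O | starting material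
15 | (2Z)-2-methylbut-2-enoic 2,4,6-trichlorobenzoic anhydride | C/C=C(/C)C(=O)OC(=O)c1c(Cl)cc(Cl)cc1Cl | intermediate (not isolated)
16 | silylene-bridged mono-angelate: as 13 with the C4-CH2OH esterified by angelic acid, 3-OH free | C/C=C(/C)C(=O)OC[C@]1(C)[C@H]2CC[C@]3(C)O[Si](C(C)(C)C)(C(C)(C)C)OC[C@H]3[C@]2(C)CC[C@H]1O | intermediate
17 | angelate triol: trans-decalin (3R,4S,5S,8S,9R,10R) with 3-OH, 8-OH, C11-OH and C4-CH2O-angelate | C/C=C(/C)C(=O)OC[C@]1(C)[C@H]2CC[C@](C)(O)[C@@H](CO)[C@]2(C)CC[C@H]1O | intermediate
18 | umbelliferone, 7-hydroxy-2H-chromen-2-one | Oc1ccc2ccc(=O)oc2c1 | starting material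
19 | CNP0139045.1, the 11-O-(2-oxo-2H-chromen-7-yl) ether of 17 | C/C=C(/C)C(=O)OC[C@]1(C)[C@H]2CC[C@](C)(O)[C@@H](COc3ccc4ccc(=O)oc4c3)[C@]2(C)CC[C@H]1O | target

**Count**
Total steps: 10. Longest linear sequence: 9 steps (steps 1 and 3–10, from geraniol); step 2 is a one-step side branch.

**Steps most likely to fail**

1. Step 7. Ring A may close through a non-chelated aldol transition state, or the aldolate may equilibrate by retro-aldol and re-aldol, so that the configuration of the C3 carbinol is eroded. Control of the C10 centre by the methyl against chain preference is also only modest, and this fallback does not correct it. The fallback sets out from 12, which is isolated as its mixture of C3 epimers by leaving out the borohydride. Dess–Martin periodinane in CH2Cl2 oxidises it to the silylene-bridged 3-oxo aldehyde F1, in which C4 is quaternary and cannot epimerise. NaBH4 in MeOH at −20 °C then reduces the aldehyde and adds hydride axially to the C3 ketone, because the equatorial path is blocked by the axial C4 methyl. This should give the equatorial carbinol and comes back to the route at 13.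

2. Step 10. Substitution at C11 is slow because this primary carbon is flanked by the quaternary C8 and C10, so elimination of the oxyphosphonium or its capture by the C8 hydroxyl may compete. The fallback sets out from 17 and forms the aryl–oxygen bond instead of the alkyl–oxygen bond: palladium-catalysed C–O coupling of the primary hydroxyl with commercial 7-bromocoumarin ([Pd(allyl)Cl]2, RockPhos, Cs2CO3, toluene, 80 °C). It makes no new intermediate (F0) and comes back at 19.

3. Step 5. Ene oxidation at the allylic positions of the 1,1-disubstituted alkene and over-oxidation may compete with oxidation of the prenyl methyl. The fallback sets out from 8 and rebuilds the enal terminus by cleavage and olefination. mCPBA (1 equiv, NaHCO3, CH2Cl2, −20 °C) epoxidises the more electron-rich trisubstituted alkene to the 6,7-epoxide F2. H5IO6 in THF/Et2O at 0 °C cleaves it to the nor-aldehyde F3. Wittig olefination with Ph3P=C(CH3)CHO in toluene at 80 °C gives the (E)-enal and comes back at 10.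

**Further compounds**
F1 | step 7 | silylene-bridged 3-oxo aldehyde: 12 with C3 ketone in place of the carbinol | O=C[C@]1(C)[C@H]2CC[C@]3(C)O[Si](C(C)(C)C)(C(C)(C)C)OC[C@H]3[C@]2(C)CCC1=O
F0 | step 10 | none | none
F2 | step 5 | 6,7-epoxide of 8 (both configurations at the new epoxide carbon) | CC1(C)OC1CC[C@]2(C)O[Si](C(C)(C)C)(C(C)(C)C)OC[C@H]2C(=C)CCC3OCCO3
F3 | step 5 | 3-[(4S,5R)-2,2-di-tert-butyl-5-[4-(1,3-dioxolan-2-yl)but-1-en-2-yl]-4-methyl-1,3,2-dioxasilinan-4-yl]propanal | O=CCC[C@]1(C)O[Si](C(C)(C)C)(C(C)(C)C)OC[C@H]1C(=C)CCC2OCCO2
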